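## Retrosynthetic overview
1. The Z‑ene‑dione comes from oxidative opening of a 2,3,5‑trisubstituted furan in the last step, so the working target is the furan‑bridged macrocycle.
2. The butenolide and 13‑membered carbocycle come from transannular RCM (C11=C12) of a 13‑membered macrolactone, itself made by macrolactonisation (C10–O/C20).
3. The C1–C2 bond and both its stereocentres come from a chiral‑phosphoric‑acid‑catalysed anti‑allylboration of a "west" furfural with an achiral "east" (E)‑allylboronate.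
4. In the west fragment, C10 comes from Ru transfer hydrogenation of an ynone, and the furan from aldol/cyclodehydration of a cyclopropyl methyl ketone.
5. C7 and C8 come from an OH‑directed Simmons–Smith reaction on an (S)‑allylic alcohol made by ketoreductase reduction of an achiral enone. Ring order: cyclopropane, furan, macrolactone, butenolide/carbocycle, then furan opening.

Assumption 1: cembranoid‑type labels are used. C1 = CH(isopropenyl), C2 = CHOAc, C3–C6 = ene‑dione (or furan), C7/C8/C9 = cyclopropane CH/C(Me)/CH2, C10 = lactone CH–O, C11=C12, C20 = lactone C=O, C13 and C14 = CH2CH2. The SMILES reads as 1S,2S,7S,8S,10S with a 4Z alkene and C6 trans to C10 on the cyclopropane.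

Assumption 2: the ketoreductase is chosen from a Prelog‑selective panel, with ADH‑A (Rhodococcus ruber) as the default.

## West fragment

**Step 1**
Reactants: 1 prop‑2‑yn‑1‑ol
Product: 2 (E)‑3‑iodo‑2‑methylprop‑2‑en‑1‑ol
Conditions: AlMe3 (3 equiv), Cp2ZrCl2 (0.25 equiv), CH2Cl2, 0 °C→rt; then I2, THF, −30→0 °C
Reagents that add atoms: trimethylaluminium C[Al](C)C (CH3); iodine II (I)
Why: Negishi Zr‑catalysed carboalumination adds Me and Al syn, and iodinolysis proceeds with retention, which fixes CH2OH trans to I (the future C10/C6 trans relationship).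

**Step 2**
Reactants: 2
Product: 3 (E)‑tert‑butyl[(3‑iodo‑2‑methylprop‑2‑en‑1‑yl)oxy]diphenylsilane
Conditions: TBDPSCl, imidazole, CH2Cl2, rt
Reagents that add atoms: TBDPSCl CC(C)(C)[Si](Cl)(c1ccccc1)c1ccccc1
Why: This silyl ether formation installs TBDPS because it survives t‑BuLi, Zn carbenoid, LDA and the later acid‑mediated furan formation.

**Step 3**
Reactants: 3; 4 N‑methoxy‑N‑methylacetamide
Product: 5 (E)‑5‑(TBDPS‑oxy)‑4‑methylpent‑3‑en‑2‑one
Conditions: t‑BuLi (2.1 equiv), Et2O, −78 °C; then 4, −78→0 °C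
Reagents that add atoms: 4, CC(=O)N(C)OC (acetyl)
Why: Li–I exchange gives a configurationally stable vinyllithium, and Weinreb ketone synthesis stops at the ketone with the alkene geometry retained.

**Step 4 (enzymatic; first stereocentre)**
Reactants: 5
Product: 6 (2S,3E)‑5‑(TBDPS‑oxy)‑4‑methylpent‑3‑en‑2‑ol
Conditions: Prelog‑selective ketoreductase (KRED/NAD(P)H‑dependent alcohol dehydrogenase, EC 1.1.1; e.g. ADH‑A), NAD+ (cat.), i‑PrOH (15 % v/v), KPi pH 7.0, 5 % DMSO, 30 °C, N2 sweep to remove acetone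
Reagents that add atoms: none
Why: In this biocatalytic asymmetric ketone reduction, a methyl/large ketone is the ideal KRED substrate class, and Re‑face (Prelog) hydride delivery sets C6 as S (expected >99 % ee) without touching the C=C.

**Step 5**
Reactants: 6
Product: 7 (1S)‑1‑[(1S,2S)‑2‑(TBDPS‑oxymethyl)‑2‑methylcyclopropyl]ethan‑1‑ol
Conditions: Et2Zn (4 equiv), CH2I2 (8 equiv), CH2Cl2, −20→0 °C
Reagents that add atoms: diiodomethane ICI (CH2 = C9)
Why: In this alkoxide‑directed Simmons–Smith (Furukawa) cyclopropanation, A(1,3) strain with the cis C8‑methyl locks the carbinol H in the alkene plane, so CH2 arrives on the oxygen face; the stereospecific addition gives 7S,8S (expected dr >20:1).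

**Step 6**
Reactants: 7
Product: 8 1‑[(1S,2S)‑2‑(TBDPS‑oxymethyl)‑2‑methylcyclopropyl]ethan‑1‑one
Conditions: Dess–Martin periodinane, NaHCO3, CH2Cl2, 0 °C→rt
Reagents that add atoms: none
Why: This neutral Dess–Martin oxidation removes the relay stereocentre after it has done its job, and the cyclopropyl α‑CH does not enolise, so C7 is retained.

**Step 7**
Reactants: 8; 9 1‑(tert‑butyldimethylsilyloxy)propan‑2‑one
Product: 10 1‑[(1S,2S)‑2‑(TBDPS‑oxymethyl)‑2‑methylcyclopropyl]‑4‑(TBS‑oxy)‑3‑hydroxy‑3‑methylbutan‑1‑one (C4 epimers)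
Conditions: LDA, THF, −78 °C; 9; AcOH quench at −78 °C
Reagents that add atoms: 9, CC(=O)CO[Si](C)(C)C(C)(C)C
Why: In this kinetic lithium‑enolate aldol addition, the methyl side is deprotonated and adds to the activated α‑silyloxy ketone, and the new carbinol centre is erased in step 8.

**Step 8**
Reactants: 10
Product: 11 tert‑butyl{[(1S,2S)‑1‑methyl‑2‑(4‑methylfuran‑2‑yl)cyclopropyl]methoxy}diphenylsilane
Conditions: CSA (0.2 equiv), MeOH–CH2Cl2 (1:4), 0 °C→rt
Reagents that add atoms: none
Why: Selective primary‑TBS cleavage releases a γ‑hydroxy ketone that closes to a hemiketal and loses two molecules of water (Paal–Knorr‑type cyclodehydration) to give the furan, while TBDPS and the non‑ionisable CH2O group at C10 are inert.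

**Step 9**
Reactants: 11
Product: 12 [(1S,2S)‑1‑methyl‑2‑(4‑methylfuran‑2‑yl)cyclopropyl]methanol
Conditions: TBAF, THF, rt
Reagents that add atoms: none
Why: Fluoride desilylation is mildly basic and non‑acidic, so it is harmless to the furyl cyclopropane.

**Step 10**
Reactants: 12
Product: 13 (1S,2S)‑1‑methyl‑2‑(4‑methylfuran‑2‑yl)cyclopropane‑1‑carbaldehyde
Conditions: Dess–Martin periodinane, NaHCO3, CH2Cl2, 0 °C
Reagents that add atoms: none
Why: This buffered Dess–Martin oxidation gives a non‑enolisable aldehyde, and no Lewis or Brønsted acid is present that could open the donor–acceptor cyclopropane.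

**Step 11**
Reactants: 13; 14 ethynyltrimethylsilane
Product: 15 1‑[(1S,2S)‑1‑methyl‑2‑(4‑methylfuran‑2‑yl)cyclopropyl]‑3‑(trimethylsilyl)prop‑2‑yn‑1‑ol (C10 epimers)
Conditions: 14, n‑BuLi, THF, −78 °C; then 13
Reagents that add atoms: 14, C#C[Si](C)(C)C
Why: This is a 1,2‑addition of a lithium acetylide, and its stereochemical outcome is irrelevant because C10 is reset in steps 12 and 13.

**Step 12**
Reactants: 15
Product: 16 1‑[(1S,2S)‑1‑methyl‑2‑(4‑methylfuran‑2‑yl)cyclopropyl]‑3‑(trimethylsilyl)prop‑2‑yn‑1‑one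
Conditions: Dess–Martin periodinane, NaHCO3, CH2Cl2, 0 °C→rt
Reagents that add atoms: none
Why: Dess–Martin oxidation converges both epimers to a single ynone.

**Step 13**
Reactants: 16
Product: 17 (1R)‑1‑[(1S,2S)‑1‑methyl‑2‑(4‑methylfuran‑2‑yl)cyclopropyl]‑3‑(trimethylsilyl)prop‑2‑yn‑1‑ol
Conditions: Ru(p‑cymene)[(R,R)‑TsDPEN] (5 mol %), i‑PrOH, rt
Reagents that add atoms: none
Why: In this Noyori–Ikariya asymmetric transfer hydrogenation of an ynone, the alkynyl group takes the "aryl" site, so the (R,R) catalyst sets C10 in the target sense under catalyst control; the descriptor is R only because of the Si atom.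

**Step 14**
Reactants: 17
Product: 18 (1S)‑1‑[(1S,2S)‑1‑methyl‑2‑(4‑methylfuran‑2‑yl)cyclopropyl]prop‑2‑yn‑1‑ol
Conditions: K2CO3, MeOH, rt
Reagents that add atoms: none
Why: This is a protodesilylation of the alkynylsilane, and the geometry at C10 is unchanged (the R→S switch is a CIP change only).

**Step 15**
Reactants: 18
Product: 19 (1S)‑1‑[(1S,2S)‑1‑methyl‑2‑(4‑methylfuran‑2‑yl)cyclopropyl]prop‑2‑en‑1‑ol
Conditions: H2 (1 atm), Lindlar catalyst, quinoline, EtOAc, rt, stopped at 1 equiv H2
Reagents that add atoms: none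
Why: Lindlar semihydrogenation of the terminal alkyne leaves the furan and cyclopropane untouched on the poisoned catalyst.

**Step 16**
Reactants: 19
Product: 20 triethyl{(1S)‑1‑[(1S,2S)‑1‑methyl‑2‑(4‑methylfuran‑2‑yl)cyclopropyl]prop‑2‑en‑1‑yloxy}silane
Conditions: TESCl, imidazole, DMAP (cat.), DMF, rt
Reagents that add atoms: TESCl CC[Si](Cl)(CC)CC
Why: This silyl ether formation uses TES because it tolerates n‑BuLi yet is later removed by fluoride next to an acetate.

**Step 17**
Reactants: 20
Product: 21 3‑methyl‑5‑{(1S,2S)‑2‑methyl‑2‑[(1S)‑1‑(triethylsilyloxy)prop‑2‑en‑1‑yl]cyclopropyl}furan‑2‑carbaldehyde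
Conditions: n‑BuLi (1.2 equiv), THF, −78→0 °C; DMF, −78 °C→rt
Reagents that add atoms: DMF CN(C)C=O (CHO = C2)
Why: α‑Lithiation of the furan followed by formylation is regiospecific because only one furan α‑H remains.

## East fragment (achiral)

**Step 18**
Reactants: 22 2‑(diethoxyphosphoryl)acetic acid; 23 2‑(trimethylsilyl)ethanol
Product: 24 2‑(trimethylsilyl)ethyl 2‑(diethoxyphosphoryl)acetate
Conditions: EDC·HCl, DMAP (cat.), CH2Cl2, rt
Reagents that add atoms: 23, OCC[Si](C)(C)C
Why: Steglich‑type esterification installs a TMSE ester, which is fluoride‑cleavable and orthogonal to the final acetate.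

**Step 19**
Reactants: 24; 25 2‑(2‑bromoethyl)‑1,3‑dioxolane
Product: 26 2‑(trimethylsilyl)ethyl 2‑(diethoxyphosphoryl)‑4‑(1,3‑dioxolan‑2‑yl)butanoate (racemic)
Conditions: NaH, DMF, 0 °C; 25, NaI (cat.), 60 °C
Reagents that add atoms: 25, BrCCC1OCCO1
Why: This is an SN2 alkylation of the stabilised phosphonoacetate anion, and the racemic α‑centre is erased in step 20.

**Step 20**
Reactants: 26
Product: 27 2‑(trimethylsilyl)ethyl 4‑(1,3‑dioxolan‑2‑yl)‑2‑methylidenebutanoate
Conditions: 37 % aq HCHO, K2CO3, THF–H2O, rt→40 °C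
Reagents that add atoms: formaldehyde C=O (=CH2)
Why: Horner–Wadsworth–Emmons methylenation under Villieras conditions gives the α‑substituted acrylate.

**Step 21**
Reactants: 27
Product: 28 2‑(trimethylsilyl)ethyl 2‑methylidene‑5‑oxopentanoate
Conditions: 1 M HCl, THF, rt
Reagents that add atoms: water O (aldehyde O)
Why: This acetal hydrolysis leaves the TMSE ester and acrylate intact, since both are stable to dilute acid.

**Step 22**
Reactants: 28; 29 2‑(triphenyl‑λ5‑phosphanylidene)propanal
Product: 30 2‑(trimethylsilyl)ethyl (5E)‑6‑methyl‑2‑methylidene‑7‑oxohept‑5‑enoate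
Conditions: toluene, BHT (cat.), 80 °C
Reagents that add atoms: 29, CC(C=O)=P(c1ccccc1)(c1ccccc1)c1ccccc1
Why: This stabilised‑ylide Wittig olefination is under thermodynamic control and gives the E‑trisubstituted enal (>20:1).

**Step 23**
Reactants: 30
Product: 31 2‑(trimethylsilyl)ethyl (5E)‑7‑hydroxy‑6‑methyl‑2‑methylidenehept‑5‑enoate
Conditions: NaBH4, CeCl3·7H2O, MeOH, −20 °C
Reagents that add atoms: none
Why: Luche 1,2‑reduction is selective for the enal over the acrylate ester.

**Step 24**
Reactants: 31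
Product: 32 2‑(trimethylsilyl)ethyl (5E)‑7‑acetoxy‑6‑methyl‑2‑methylidenehept‑5‑enoate
Conditions: Ac2O, pyridine, DMAP (cat.), CH2Cl2, 0 °C
Reagents that add atoms: acetic anhydride CC(=O)OC(C)=O
Why: Acetylation turns the allylic alcohol into a leaving group for Pd.

**Step 25**
Reactants: 32; 33 bis(pinacolato)diboron
Product: 34 2‑(trimethylsilyl)ethyl (5E)‑6‑methyl‑2‑methylidene‑7‑(4,4,5,5‑tetramethyl‑1,3,2‑dioxaborolan‑2‑yl)hept‑5‑enoate
Conditions: Pd2(dba)3 (2.5 mol %), DMSO, 50 °C
Reagents that add atoms: 33, CC1(C)OB(OC1(C)C)B1OC(C)(C)C(C)(C)O1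
Why: Miyaura allylic borylation via the syn π‑allyl‑Pd complex places boron at the primary terminus with the E geometry kept, and any minor Z isomer is removed by chromatography.

## Union and endgame

**Step 26**
Reactants: 21; 34 (1.5 equiv)
Product: 35 2‑(trimethylsilyl)ethyl (5S)‑5‑[(S)‑hydroxy(3‑methyl‑5‑{(1S,2S)‑2‑methyl‑2‑[(1S)‑1‑(triethylsilyloxy)prop‑2‑en‑1‑yl]cyclopropyl}furan‑2‑yl)methyl]‑6‑methyl‑2‑methylidenehept‑6‑enoate
Conditions: (S)‑TRIP phosphoric acid (10 mol %), 4 Å MS, toluene, −30→0 °C; aq NaHCO3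
Reagents that add atoms: 34 (all atoms except Bpin)
Why: In this chiral‑Brønsted‑acid‑catalysed allylboration through a closed Zimmerman–Traxler chair, the E‑boronate gives the anti C1/C2 pair, the Si‑face‑selective (S) catalyst sets 2S and hence 1S, and the allyl transposition creates the isopropenyl group.

**Step 27**
Reactants: 35
Product: 36 the C2 acetate of 35
Conditions: Ac2O, Et3N, DMAP (cat.), CH2Cl2, 0 °C
Reagents that add atoms: acetic anhydride CC(=O)OC(C)=O
Why: This acetylation installs the natural acetate, which also blocks C2–OH from lactonising and from Achmatowicz chemistry later; configuration is retained.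

**Step 28**
Reactants: 36
Product: 37 (5S)‑5‑[(S)‑acetoxy(5‑{(1S,2S)‑2‑[(1S)‑1‑hydroxyprop‑2‑en‑1‑yl]‑2‑methylcyclopropyl}‑3‑methylfuran‑2‑yl)methyl]‑6‑methyl‑2‑methylidenehept‑6‑enoic acid
Conditions: TASF (5 equiv), DMF, 0 °C→rt; pH 5 phosphate work‑up
Reagents that add atoms: none
Why: Near‑neutral fluoride cleavage removes the TES ether and fragments the TMSE ester in one operation without touching the acetate.

**Step 29**
Reactants: 37
Product: 38 the 13‑membered macrolactone (C10–O–C20), retaining the C10 vinyl, C12 methylidene, C1 isopropenyl and C2 OAc groups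
Conditions: MNBA (1.5 equiv), DMAP (6 equiv), toluene, syringe‑pump addition over 16 h, 40 °C, 1 mM
Reagents that add atoms: none
Why: Shiina macrolactonisation acylates the only free hydroxyl at oxygen, so C10 is retained.

**Step 30**
Reactants: 38
Product: 39 the furan‑bridged macrocycle, i.e. the target with C3–C6 as a 3‑methylfuran‑2,5‑diyl unit (1S,2S,7S,8S,10S)
Conditions: Grubbs II (2 × 10 mol %), 1,4‑benzoquinone (20 mol %), toluene (1 mM), 80 °C, Ar sparge
Reagents that add atoms: none (ethylene is lost)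
Why: Transannular ring‑closing metathesis of the allyl‑ester/acrylate pair favours five‑membered butenolide formation, which simultaneously creates the 13‑membered carbocycle, and the isopropenyl group is a poor metathesis partner.

**Step 31**
Reactants: 39
Product: 40 target
Conditions: m‑CPBA (1.05 equiv), NaHCO3, CH2Cl2, −10→0 °C
Reagents that add atoms: m‑CPBA O=C(OO)c1cccc(Cl)c1 (one O)
Why: In this oxidative furan ring opening via the furan epoxide, the electron‑rich trialkylfuran reacts faster than the isopropenyl or butenolide C=C, and the ring geometry delivers the Z‑ene‑dione with no stereocentre affected.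

## Compound list
1 | prop‑2‑yn‑1‑ol | C#CCO | starting material
2 | (E)‑3‑iodo‑2‑methylprop‑2‑en‑1‑ol | OC/C(C)=C/I | intermediate
3 | TBDPS ether of 2 | CC(C)(C)[Si](OC/C(C)=C/I)(c1ccccc1)c1ccccc1 | intermediate
4 | N‑methoxy‑N‑methylacetamide | CC(=O)N(C)OC | starting material
5 | (E)‑5‑(TBDPS‑oxy)‑4‑methylpent‑3‑en‑2‑one | CC(=O)/C=C(\C)CO[Si](c1ccccc1)(c1ccccc1)C(C)(C)C | intermediate
6 | (2S,3E)‑5‑(TBDPS‑oxy)‑4‑methylpent‑3‑en‑2‑ol | C[C@H](O)/C=C(\C)CO[Si](c1ccccc1)(c1ccccc1)C(C)(C)C | intermediate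
7 | (1S)‑1‑[(1S,2S)‑2‑(TBDPS‑oxymethyl)‑2‑methylcyclopropyl]ethanol | CC(C)(C)[Si](c1ccccc1)(c1ccccc1)OC[C@@]1(C)C[C@@H]1[C@H](C)O | intermediate
8 | cyclopropyl methyl ketone | CC(C)(C)[Si](c1ccccc1)(c1ccccc1)OC[C@@]1(C)C[C@@H]1C(C)=O | intermediate
9 | 1‑(TBS‑oxy)propan‑2‑one | CC(=O)CO[Si](C)(C)C(C)(C)C | starting material
10 | aldol adduct (C4 epimers) | CC(C)(C)[Si](c1ccccc1)(c1ccccc1)OC[C@@]1(C)C[C@@H]1C(=O)CC(C)(O)CO[Si](C)(C)C(C)(C)C | intermediate
11 | furyl cyclopropane TBDPS ether | CC(C)(C)[Si](c1ccccc1)(c1ccccc1)OC[C@@]1(C)C[C@@H]1c1cc(C)co1 | intermediate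
12 | [(1S,2S)‑1‑methyl‑2‑(4‑methylfuran‑2‑yl)cyclopropyl]methanol | OC[C@@]1(C)C[C@@H]1c1cc(C)co1 | intermediate
13 | (1S,2S)‑1‑methyl‑2‑(4‑methylfuran‑2‑yl)cyclopropanecarbaldehyde | O=C[C@@]1(C)C[C@@H]1c1cc(C)co1 | intermediate
14 | ethynyltrimethylsilane | C#C[Si](C)(C)C | starting material
15 | TMS‑propargylic alcohol (C10 epimers) | C[Si](C)(C)C#CC(O)[C@@]1(C)C[C@@H]1c1cc(C)co1 | intermediate
16 | TMS‑ynone | C[Si](C)(C)C#CC(=O)[C@@]1(C)C[C@@H]1c1cc(C)co1 | intermediate
17 | (1R)‑TMS‑propargylic alcohol | C[Si](C)(C)C#C[C@H](O)[C@@]1(C)C[C@@H]1c1cc(C)co1 | intermediate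
18 | (1S)‑propargylic alcohol | C#C[C@H](O)[C@@]1(C)C[C@@H]1c1cc(C)co1 | intermediate
19 | (1S)‑allylic alcohol | C=C[C@H](O)[C@@]1(C)C[C@@H]1c1cc(C)co1 | intermediate
20 | TES ether of 19 | C=C[C@H](O[Si](CC)(CC)CC)[C@@]1(C)C[C@@H]1c1cc(C)co1 | intermediate
21 | west furfural | C=C[C@H](O[Si](CC)(CC)CC)[C@@]1(C)C[C@@H]1c1cc(C)c(C=O)o1 | intermediate
22 | 2‑(diethoxyphosphoryl)acetic acid | OC(=O)CP(=O)(OCC)OCC | starting material
23 | 2‑(trimethylsilyl)ethanol | OCC[Si](C)(C)C | starting material
24 | TMSE diethylphosphonoacetate | CCOP(=O)(OCC)CC(=O)OCC[Si](C)(C)C | intermediate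
25 | 2‑(2‑bromoethyl)‑1,3‑dioxolane | BrCCC1OCCO1 | starting material
26 | alkylated phosphonate (racemic) | CCOP(=O)(OCC)C(CCC1OCCO1)C(=O)OCC[Si](C)(C)C | intermediate
27 | acrylate acetal | C=C(CCC1OCCO1)C(=O)OCC[Si](C)(C)C | intermediate
28 | TMSE 2‑methylidene‑5‑oxopentanoate | C=C(CCC=O)C(=O)OCC[Si](C)(C)C | intermediate
29 | 2‑(triphenylphosphoranylidene)propanal | CC(C=O)=P(c1ccccc1)(c1ccccc1)c1ccccc1 | starting material
30 | (5E)‑enal | C=C(CC/C=C(\C)C=O)C(=O)OCC[Si](C)(C)C | intermediate
31 | (5E)‑allylic alcohol | C=C(CC/C=C(\C)CO)C(=O)OCC[Si](C)(C)C | intermediate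
32 | (5E)‑allylic acetate | C=C(CC/C=C(\C)COC(C)=O)C(=O)OCC[Si](C)(C)C | intermediate
33 | bis(pinacolato)diboron | CC1(C)OB(OC1(C)C)B1OC(C)(C)C(C)(C)O1 | starting material
34 | east (E)‑allylboronate | C=C(CC/C=C(\C)CB1OC(C)(C)C(C)(C)O1)C(=O)OCC[Si](C)(C)C | intermediate
35 | coupled C2 alcohol | C=C[C@H](O[Si](CC)(CC)CC)[C@@]1(C)C[C@@H]1c1cc(C)c(o1)[C@@H](O)[C@@H](CCC(=C)C(=O)OCC[Si](C)(C)C)C(C)=C | intermediate
36 | C2 acetate | C=C[C@H](O[Si](CC)(CC)CC)[C@@]1(C)C[C@@H]1c1cc(C)c(o1)[C@@H](OC(C)=O)[C@@H](CCC(=C)C(=O)OCC[Si](C)(C)C)C(C)=C | intermediate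
37 | seco acid | C=C[C@H](O)[C@@]1(C)C[C@@H]1c1cc(C)c(o1)[C@@H](OC(C)=O)[C@@H](CCC(=C)C(=O)O)C(C)=C | intermediate
38 | macrolactone | C=C[C@H](O3)[C@@]1(C)C[C@@H]1c1cc(C)c(o1)[C@@H](OC(C)=O)[C@@H](CCC(=C)C3=O)C(C)=C | intermediate
39 | furan‑bridged macrocycle | C=C(C)[C@@H]1CCC2=C[C@H](OC2=O)[C@@]2(C)C[C@@H]2c2cc(C)c(o2)[C@H]1OC(C)=O | intermediate
40 | target | C=C(C)[C@@H]1CCC2=C[C@H](OC2=O)[C@@]2(C)C[C@@H]2C(=O)/C=C(/C)C(=O)[C@H]1OC(C)=O | target

## Totals
Total steps: 31. Longest linear sequence: 23 (steps 1–17, then 26–31). The east branch is 8 steps.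

## Steps most likely to fail, with fallbacks
1. **Step 29, macrolactonisation.** The C10 alcohol is hindered (neopentyl‑type and allylic) and the ring is rigid.
   - Fallback: reverse the ring‑forming order.
   - Formylate 19 as its dianion, then esterify its C10–OH intermolecularly with the free acid of O‑silylated 31.
   - Close the butenolide by an ordinary five‑ring RCM on the open chain.
   - Convert the allylic alcohol to the bromide and close the carbocycle at C1–C2 by an intramolecular, anti‑selective Nozaki–Hiyama–Kishi allylation.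
   - Finish with acetylation and step 31.
2. **Step 30, transannular RCM.** The ester must adopt the s‑cis form inside the macrolactone, and the vinyl group is hindered.
   - Fallback: replace metathesis with an intramolecular Horner–Wadsworth–Emmons reaction.
   - Omit step 20 so that C12 stays as the α‑phosphono ester.
   - Carry C11 as a protected CH2OH, made from the vinyl group of 20 by OsO4/NaIO4 cleavage, reduction and protection.
   - After macrolactonisation, unmask and oxidise C11 to the aldehyde and close the butenolide with LiCl/DBU.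
3. **Step 26, allylboration.** The β,γ‑disubstituted boronate is slow to react with an electron‑rich furfural, and the dr depends on the E/Z purity of 34.
   - Fallback: set C1 and C2 by a proline‑catalysed anti cross‑aldol of 21 with TMSE 2‑methylidene‑6‑oxohexanoate as the donor.
   - Acetylate C2–OH, then build the isopropenyl group from the new CHO by MeMgBr addition, oxidation and non‑basic Lombardo or Petasis methylenation.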